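(All runs are simulated for an exercise.)

Answer two questions about the flask.

| setting | larch | elm | flask |
|---|---|---|---|
| free monomer | 0.50 M (fed, over 4.0 h) | 0.50 M (fed, over 4.0 h) | 0.50 M (fed, over 4.0 h) |
| initiator | 3.4 mM | 7.5 mM | 5.0 mM |
| remark | run made earlier; the fed solution adds 0.50 times the starting volume | run made earlier; the fed solution adds 0.50 times the starting volume | the fed solution adds 0.50 times the starting volume |
| time |  |  | 4.0 h |

- larch (time / h: monomer in chains / %, free monomer / %): 0.250: 0, 6.0; 0.417: 0.2, 10.5; 0.667: 1.4, 15.4; 1.33: 4.0, 29.8; 2.00: 7.2, 42.9; 3.00: 14.3, 60.6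
- elm (time / h: monomer in chains / %, free monomer / %): 0.250: 0, 6.4; 0.417: 0.6, 9.4; 0.667: 1.7, 15.6; 1.33: 5.4, 28.1; 2.00: 10.2, 40.2; 3.00: 19.8, 55.2

(each reading ± 0.3 percentage points)

- every charge counts on the volume at the start, and the solution that is fed holds the whole dose
- the average divides the monomer in chains by the number of chains, living and dead together; two radicals that join make one chain
- the earlier runs do not show the number of chains; that part of a forecast is a guess
- percentages count the whole charge, also what has not yet gone in

* average number of monomer units in a chain (living and dead chains, two that joined counted as one) at 4.0 h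
* part of the free monomer that has reacted at 4.0 h

Turn the second question round. What would put half of the charge in chains by 4.0 h, when dosing ends? Read a rate first. From 2.00 h to 3.00 h, divide the gain in chains by the mean free monomer, both as fractions of the charge. Then scale by the root of the initiator charges.

| Run | Initiator | Rate read | Scaled to the flask |
|---|---|---|---|
| larch | 3.4 mM | 0.137 h⁻¹ | 0.166 h⁻¹ |
| elm | 7.5 mM | 0.201 h⁻¹ | 0.164 h⁻¹ |

The rates read stand at a ratio of 1.47, and the root of the charges is 1.49. Take k = 0.165 h⁻¹, the share of the free monomer present that enters chains per hour, a pseudo-first-order constant.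

Free monomer cannot exceed what has gone in, which averages half the charge over dosing. So, at steady k, half the charge in chains needs k·tf of at least 1. The flask stands at 0.661.

Now compute the correction. Scaled to the flask, monomer in chains at 3.00 h comes to about 16.8 %. By my reckoning, the last hour at k adds about 10.8 %. That makes c about 27.6 %. The readings do not show the number of chains, so leave dp a guess.

The forecast gives 65 and 27 %, slightly under my c, and it too holds “so rate goes as √I”.

The flask gives 58.7 and 26.2 %.

    initiator → 2 initiating radical (k = 4.10 × 10⁻⁵ s⁻¹)
    2 growing radical → dead chain (k = 1.80 × 10⁸ L mol⁻¹ s⁻¹)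
    free monomer + growing radical → monomer in chains + growing radical, rate k3*[growing radical]*[free monomer] (k = 1800 L mol⁻¹ s⁻¹)
    free monomer + initiating radical → growing radical + monomer in chains (k = 13000 L mol⁻¹ s⁻¹)

In the flask, initiator at 3.37 mM or 7.09 mM moves c by 4 points. Read k in the flask from 2.00 h to 4.0 h: it is 0.153 h⁻¹, so k·tf is 0.611. The neighbour flask left until 10 h reaches c = 61.7 % with 38.3 % free, and its k after 4.0 h reads 0.106 h⁻¹.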